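One micromolar of second catalyst working for one minute is the unit we reckon in. Starting material passes over the free catalyst to intermediate, intermediate meets reagent on the second catalyst to give product, and the protic impurity quenches starting material. So we take the charge less the impurity, S = 95.0%, as the ceiling for product P. Reagent is charged at 20.0 mM, twice the 10 mM of starting material, and each product uses one reagent, so at the ceiling reagent stands at 52.5% of its charge and the second step slows with it. As a rough reckoning we still treat that step as first-order in intermediate, with a constant b proportional to the second catalyst concentration c.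

| flask | starting material | reagent | protic impurity | free catalyst | second catalyst | temperature | remark | time |
|---|---|---|---|---|---|---|---|---|
| theta | 10 mM | 20 mM | 0.50 mM | 50 µM | 14 µM | 25 °C | run made earlier |  |
| beta | 10 mM | 20 mM | 0.50 mM | 50 µM | 44 µM | 40 °C | run made earlier |  |
| alpha | 10 mM | 20 mM | 0.50 mM | 50 µM | 130 µM | 25 °C | run made earlier |  |
| green | 10 mM | 20.0 mM | 0.500 mM | 50 µM | 150 µM | 40 °C |  | 6.0 min |
| red | 10 mM | 20.0 mM | 0.500 mM | 50 µM | 80 µM | 40 °C |  | 6.0 min |
| blue | 10 mM | 20.0 mM | 0.500 mM | 50 µM | 15 µM | 40 °C |  | 6.0 min |
| ochre | 10 mM | 20.0 mM | 0.500 mM | 50 µM | 50 µM | 40 °C |  | 6.0 min |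
| grey | 10 mM | 20.0 mM | 0.500 mM | 50 µM | 12 µM | 40 °C |  | 6.0 min |

- the flasks by amount of product, in percent of the starting material charged, highest first, at 6.0 min (green / red / blue / ochre / grey)
- the amount of product, in percent of the starting material charged of the flask you put first, at 6.0 min
- the amount of product, in percent of the starting material charged of the flask you put last, at 6.0 min

The beta run stands at the same 40 °C as the flasks, so its table is the one we read.

| run | time / min | product / % |
|---|---|---|
| theta | 2.00 | 1.7 |
| theta | 3.00 | 2.5 |
| theta | 5.00 | 6.1 |
| theta | 6.00 | 9.6 |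
| theta | 8.00 | 13.9 |
| beta | 0.417 | 1.9 |
| beta | 1.00 | 4.6 |
| beta | 2.00 | 14.2 |
| beta | 3.00 | 24.9 |
| beta | 4.00 | 34.8 |
| alpha | 0.833 | 2.8 |
| alpha | 2.00 | 11.5 |
| alpha | 4.00 | 29.5 |
| alpha | 6.00 | 47.0 |
| alpha | 8.00 | 60.2 |

(each reading ± 0.5 percentage points)

The early rows lag: 4.6% at 1.00 min, then 14.2% at 2.00 min. We use the last two rows and form L = ln(S/(S−P)), which a first-order stage makes straight in time. L reads 0.304 at 3.00 min and 0.456 at 4.00 min, so b in the beta run reads 0.152 min⁻¹. Dividing by beta's 44 µM gives the hand-over constant κ, the first-order rate per unit of second catalyst, 57.7 M⁻¹ s⁻¹. Drawn back to where L vanishes, the same line gives a lag τ of 1.00 min. Both are readings from two rows, and each reading scatters with a standard deviation of 0.5 percentage points.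

Our rule, with b held constant, is P = S(1 − exp(−κc(t − τ))), which rises with c at a fixed time. It puts the flasks in order of second catalyst, with green at 87.9% and grey at 17.8%.

The forecast gives green > red > ochre > blue > grey, with 65% for green and 27% for grey, and says: “At high second catalyst, the first step limits the rate, so green, red and ochre bunch together.” Its order is ours, but its two numbers differ from ours. Its figure for grey is what the doubling rule for temperature gives from the theta run.

The flasks give green > red > ochre > blue > grey, with green at 80.3% and grey at 20.3%.

    starting material + free catalyst → free catalyst + intermediate (k = 200 M⁻¹ s⁻¹, Ea = 41.0 kJ mol⁻¹)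
    reagent + second catalyst + intermediate → second catalyst + product (k = 4100 M⁻² s⁻¹, Ea = 35.0 kJ mol⁻¹)
    starting material + protic impurity → quenched substrate (k = 33.0 M⁻¹ s⁻¹, Ea = 45.0 kJ mol⁻¹)
    (constants at 40 °C)

For grey, κc(t − τ) was 0.207, which gave 17.8% against the 20.3% found. For green the rule gave 87.9% against 80.3%. Now take a neighbour of grey, charged with 0.020 mM of second catalyst, with the time held at 6.0 min. There κc is 0.0692 min⁻¹, and the rule gives 27.8%. The neighbour flask gives 30.4%.

The runs stem from a simulated flask with made-up constants, and the scatter is random.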